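**Retrosynthetic overview**
- The target is a 20-membered cyclophane with no stereocentre. Ring A (1,3,5-pattern: OH, aryl ether O, chain) and ring B (2,6-dihydroxyphenyl ether, chain para to the ether O) are joined by one ether oxygen and a twelve-carbon chain, numbered C1 (on ring B) to C12 (on ring A).
- Feature used: C10–C12 beside ring A are taken back to a cinnamyl unit (C11=C12 styrene, carbonate on C10), and C9 is given two removable phenylsulfonyl groups. The only ring-forming bond is C9–C10, closed by palladium π-allyl alkylation; the macrocycle is the single ring made.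
- Precursor assembly: C8–C9 by bis-sulfone alkylation, C1–ring B by B-alkyl Suzuki coupling, the diaryl ether by Chan–Lam coupling, ring A–C12 by Suzuki coupling with a silyl-protected hydroxypropenyl boronate. The chain goes on ring B before the ether is made, so only one aryl bromide is present at a time. An acrylate Heck/hydride sequence is avoided because the bis-sulfone carbanion could add to acrylate.
- After ring closure: alkene hydrogenation, double desulfonylation, triple O-demethylation.

Key step: step 7

Step 1
Reactants: 1 bis(phenylsulfonyl)methane; 2 8-bromooct-1-ene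
Product: 3 9,9-bis(phenylsulfonyl)non-1-ene
Conditions: 1 (1.5 equiv), NaH, DMF, 0 °C to rt; then 2, NaI (cat.), 70 °C
Reagents that add atoms: none
Why: SN2 alkylation of the bis-sulfonyl-stabilised sodium carbanion at the primary bromide should give the monoalkylated product, since excess 1 and the bulk of 3 suppress a second alkylation.

Step 2
Reactants: 3 9,9-bis(phenylsulfonyl)non-1-ene; 4 4-bromo-2,6-dimethoxyphenol
Product: 6 4-[9,9-bis(phenylsulfonyl)nonyl]-2,6-dimethoxyphenol, via alkylborane 5 (not isolated)
Conditions: 3 (1.3 equiv), 9-BBN, THF, 0 °C to rt; then 4, Pd(OAc)2, SPhos, aq. K3PO4 (excess), THF, 65 °C; NH4Cl work-up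
Reagents that add atoms: none
Why: Anti-Markovnikov hydroboration with 9-BBN places boron on C1 and B-alkyl Suzuki–Miyaura coupling then joins C1 to ring B, the electron-rich SPhos ligand offsetting slow oxidative addition into the bromophenoxide; because the bis-sulfone is already in place, no alkyl bromide ever meets the phenoxide.

Step 3
Reactants: 6 4-[9,9-bis(phenylsulfonyl)nonyl]-2,6-dimethoxyphenol; 7 3-bromo-5-methoxyphenylboronic acid
Product: 8 5-[9,9-bis(phenylsulfonyl)nonyl]-2-(3-bromo-5-methoxyphenoxy)-1,3-dimethoxybenzene
Conditions: 7 (2.5 equiv), Cu(OAc)2 (1.5 equiv), pyridine, 4 Å MS, CH2Cl2, dry air, rt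
Reagents that add atoms: none
Why: Chan–Lam oxidative O-arylation at room temperature should tolerate the aryl bromide, and with pyridine as the only base the bis-sulfone C–H stays un-ionised; 2,6-disubstituted phenols are known partners when the boronic acid is in excess.

Step 4
Reactants: 8 5-[9,9-bis(phenylsulfonyl)nonyl]-2-(3-bromo-5-methoxyphenoxy)-1,3-dimethoxybenzene; 9 (E)-3-(tert-butyldimethylsilyloxy)prop-1-enylboronic acid pinacol ester
Product: 10 tert-butyldimethylsilyl ether of (E)-3-(3-{4-[9,9-bis(phenylsulfonyl)nonyl]-2,6-dimethoxyphenoxy}-5-methoxyphenyl)prop-2-en-1-ol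
Conditions: Pd(dppf)Cl2, K2CO3, 1,4-dioxane–H2O, 80 °C
Reagents that add atoms: none
Why: Suzuki–Miyaura coupling of the aryl bromide with the (E)-alkenyl boronate proceeds with retention of alkene geometry, the silyl ether keeps the allylic oxygen from being ionised by zerovalent palladium, and the reversibly formed bis-sulfone carbanion meets no electrophile.

Step 5
Reactants: 10 the silyl ether from step 4
Product: 11 (E)-3-(3-{4-[9,9-bis(phenylsulfonyl)nonyl]-2,6-dimethoxyphenoxy}-5-methoxyphenyl)prop-2-en-1-ol
Conditions: TBAF, AcOH, THF, 0 °C to rt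
Reagents that add atoms: none
Why: Fluoride-mediated desilylation, buffered with acetic acid so that the bis-sulfone stays protonated, should free the primary allylic alcohol without touching the alkene.

Step 6
Reactants: 11 the (E)-cinnamyl alcohol from step 5
Product: 12 (E)-3-(3-{4-[9,9-bis(phenylsulfonyl)nonyl]-2,6-dimethoxyphenoxy}-5-methoxyphenyl)prop-2-en-1-yl methyl carbonate
Conditions: ClCO2Me, pyridine, CH2Cl2, 0 °C
Reagents that add atoms: methyl chloroformate, COC(Cl)=O
Why: O-acylation of the primary allylic alcohol with a chloroformate gives the carbonate, and pyridine is too weak a base to ionise the bis-sulfone, so C-acylation is not expected.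

Step 7
Reactants: 12 the cinnamyl methyl carbonate from step 6
Product: 13 20-membered macrocycle: trimethyl ether of the target skeleton with an (E)-C11=C12 double bond and two phenylsulfonyl groups on C9
Conditions: Pd(PPh3)4 (10 mol %), THF, 65 °C, Ar, syringe-pump addition of 12 over about 10 h, final concentration about 1 mM
Reagents that add atoms: none
Why: Zerovalent palladium ionises the allylic carbonate to a cationic 1-aryl-π-allyl complex, and the departing methyl carbonate loses CO2 to give methoxide, which deprotonates C9–H, so the carbanion arises only where its electrophile is waiting. The soft carbanion attacks the allyl ligand at the CH2 terminus C10 on the face opposite palladium and forms the C9–C10 bond; this is a Tsuji–Trost allylic alkylation run as a macrocyclisation under neutral conditions, a known use of bis-sulfone nucleophiles. The 20-membered ring closes with all three allyl carbons C10–C12 inside the ring, whereas attack at C12 would give an 18-membered ring with a vinyl side chain. No stereocentre is created, and the E geometry of C11=C12 follows from the syn π-allyl complex. The step needs linear over branched regioselectivity, secured by the bulk of the fully substituted carbanion and the retention of styrene conjugation, and ring closure over oligomerisation, secured by slow addition at high dilution.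

Step 8
Reactants: 13 the (E)-styrenyl bis-sulfone macrocycle
Product: 14 saturated 20-membered macrocycle: trimethyl ether of the target with two phenylsulfonyl groups on C9
Conditions: H2 (1 atm), Pd/C, EtOAc, rt
Reagents that add atoms: none
Why: Heterogeneous catalytic hydrogenation should saturate the only alkene, the disubstituted styrene, while aryl sulfones, aryl methyl ethers and the diaryl ether are inert.

Step 9
Reactants: 14 the saturated bis-sulfone macrocycle
Product: 15 trimethyl ether of the target (ring A OMe, ring B 2,6-di-OMe, twelve CH2 groups)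
Conditions: Mg turnings (excess), HgCl2 (cat.), MeOH–THF, rt to 50 °C
Reagents that add atoms: none
Why: Dissolving-metal reductive desulfonylation by single-electron transfer from magnesium cleaves both C–S bonds in turn, methanol protonating each carbanion, so C9 becomes a methylene and the arenes and ethers stay untouched.

Step 10
Reactants: 15 the trimethyl ether macrocycle
Product: 16 the target triol
Conditions: BBr3, CH2Cl2, −78 °C to rt; then H2O
Reagents that add atoms: none
Why: BBr3 ether cleavage removes the three aryl methyl groups by Lewis-acid complexation and bromide attack at methyl, while the diaryl ether offers no alkyl carbon for displacement and should survive.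

**Compound list**
1 | bis(phenylsulfonyl)methane | O=S(=O)(CS(=O)(=O)c1ccccc1)c1ccccc1 | starting material
2 | 8-bromooct-1-ene | C=CCCCCCCBr | starting material
3 | 9,9-bis(phenylsulfonyl)non-1-ene | C=CCCCCCCC(S(=O)(=O)c1ccccc1)S(=O)(=O)c1ccccc1 | intermediate
4 | 4-bromo-2,6-dimethoxyphenol | COc1cc(Br)cc(OC)c1O | starting material
5 | 9-[9,9-bis(phenylsulfonyl)nonyl]-9-borabicyclo[3.3.1]nonane | O=S(=O)(c1ccccc1)C(CCCCCCCCB1C2CCCC1CCC2)S(=O)(=O)c1ccccc1 | intermediate (not isolated)
6 | 4-[9,9-bis(phenylsulfonyl)nonyl]-2,6-dimethoxyphenol | COc1cc(CCCCCCCCC(S(=O)(=O)c2ccccc2)S(=O)(=O)c2ccccc2)cc(OC)c1O | intermediate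
7 | 3-bromo-5-methoxyphenylboronic acid | COc1cc(Br)cc(B(O)O)c1 | starting material
8 | 5-[9,9-bis(phenylsulfonyl)nonyl]-2-(3-bromo-5-methoxyphenoxy)-1,3-dimethoxybenzene | COc1cc(Br)cc(Oc2c(OC)cc(CCCCCCCCC(S(=O)(=O)c3ccccc3)S(=O)(=O)c3ccccc3)cc2OC)c1 | intermediate
9 | (E)-3-(tert-butyldimethylsilyloxy)prop-1-enylboronic acid pinacol ester | CC(C)(C)[Si](C)(C)OC/C=C/B1OC(C)(C)C(C)(C)O1 | starting material
10 | tert-butyldimethylsilyl ether of (E)-cinnamyl alcohol 11 | COc1cc(/C=C/CO[Si](C)(C)C(C)(C)C)cc(Oc2c(OC)cc(CCCCCCCCC(S(=O)(=O)c3ccccc3)S(=O)(=O)c3ccccc3)cc2OC)c1 | intermediate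
11 | (E)-3-(3-{4-[9,9-bis(phenylsulfonyl)nonyl]-2,6-dimethoxyphenoxy}-5-methoxyphenyl)prop-2-en-1-ol | COc1cc(/C=C/CO)cc(Oc2c(OC)cc(CCCCCCCCC(S(=O)(=O)c3ccccc3)S(=O)(=O)c3ccccc3)cc2OC)c1 | intermediate
12 | methyl carbonate of 11 (cyclisation precursor) | COc1cc(/C=C/COC(=O)OC)cc(Oc2c(OC)cc(CCCCCCCCC(S(=O)(=O)c3ccccc3)S(=O)(=O)c3ccccc3)cc2OC)c1 | intermediate
13 | 20-membered (E)-styrenyl bis-sulfone macrocycle, trimethyl ether | COc1cc(/C=C/CC(S(=O)(=O)c2ccccc2)(S(=O)(=O)c2ccccc2)CCCCCCCC3)cc(c1)Oc1c(OC)cc3cc1OC | intermediate
14 | saturated bis-sulfone macrocycle, trimethyl ether | COc1cc(CCCC(S(=O)(=O)c2ccccc2)(S(=O)(=O)c2ccccc2)CCCCCCCC3)cc(c1)Oc1c(OC)cc3cc1OC | intermediate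
15 | trimethyl ether of the target | COc1cc2cc(c1)Oc1c(OC)cc(cc1OC)CCCCCCCCCCCC2 | intermediate
16 | target triol | Oc1cc2cc(c1)Oc1c(O)cc(cc1O)CCCCCCCCCCCC2 | target

**Step count and risks**
Total steps: 10. Longest linear sequence: 10 (steps 1 to 10; compounds 4, 7 and 9 are purchased).

Steps most likely to fail:

1. Step 7. Intermolecular alkylation may outrun ring closure, the π-allyl complex may be captured by methoxide or at the benzylic terminus, or the catalyst may decay over the long addition. The fallback is a metal-free ring closure that sets out from alcohol 11. Treatment with CBr4 and PPh3 in CH2Cl2 at 0 °C should give the cinnamyl bromide, 5-[9,9-bis(phenylsulfonyl)nonyl]-2-{3-[(E)-3-bromoprop-1-en-1-yl]-5-methoxyphenoxy}-1,3-dimethoxybenzene F1. Slow addition of this bromide to Cs2CO3 in DMF at high dilution should close the ring by direct SN2 attack of the cesium bis-sulfonyl carbanion at C10, and the route is rejoined at macrocycle 13.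

2. Step 3. O-arylation of the doubly ortho-substituted phenol may be slow, leaving room for oxidation of the electron-rich phenol by divalent copper and air and for protodeboronation of the boronic acid. The fallback is an Ullmann-type coupling that sets out from phenol 6. With 1-bromo-3-iodo-5-methoxybenzene (COc1cc(Br)cc(I)c1), CuI, picolinic acid and K3PO4 in DMSO at 90 °C under argon, the coupling should occur selectively at the C–I bond and rejoin the route at compound 8. It makes no new compound (F0).

3. Step 2. Oxidative addition into the electron-rich bromophenoxide may be sluggish, so protodeboronation and β-hydride elimination of the alkylborane could consume the chain fragment. The fallback couples a protected phenol and sets out from bromophenol 4. Benzylation (benzyl bromide, K2CO3, acetone, reflux) should give 2-(benzyloxy)-5-bromo-1,3-dimethoxybenzene F2. B-alkyl Suzuki coupling of this ether with borane 5 (Pd(dppf)Cl2, aq. K3PO4, THF, 65 °C) should give 2-(benzyloxy)-5-[9,9-bis(phenylsulfonyl)nonyl]-1,3-dimethoxybenzene F3. Hydrogenolysis (H2, Pd/C, EtOAc) then removes the benzyl group and rejoins the route at phenol 6.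

**Further compounds**
F1 | step 7 | 5-[9,9-bis(phenylsulfonyl)nonyl]-2-{3-[(E)-3-bromoprop-1-en-1-yl]-5-methoxyphenoxy}-1,3-dimethoxybenzene | COc1cc(/C=C/CBr)cc(Oc2c(OC)cc(CCCCCCCCC(S(=O)(=O)c3ccccc3)S(=O)(=O)c3ccccc3)cc2OC)c1
F0 | step 3 | none | none
F2 | step 2 | 2-(benzyloxy)-5-bromo-1,3-dimethoxybenzene | COc1cc(Br)cc(OC)c1OCc1ccccc1
F3 | step 2 | 2-(benzyloxy)-5-[9,9-bis(phenylsulfonyl)nonyl]-1,3-dimethoxybenzene | COc1cc(CCCCCCCCC(S(=O)(=O)c2ccccc2)S(=O)(=O)c2ccccc2)cc(OC)c1OCc1ccccc1
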